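**Strategy.** Ring C is disconnected at the aryl ether bond O1–C8a. The C2 stereocenter is set first, in the open chain, by an asymmetric Mukaiyama aldol between a ring A methyl ketone and the ring B aldehyde. In the key step the C2 alkoxide displaces fluoride from C8a of ring A by addition–elimination, which closes ring C. It exploits the C4 carbonyl, which sits on C4a next to C8a and takes up the charge. No bond at C2 is touched, so the (S) configuration passes on intact. The precursor is a β-hydroxy ketone with fluorine at C8a and O5 masked as a 2-methylbut-3-en-2-yl ether, which a final Claisen rearrangement turns into 5-OH and 6-prenyl.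

Key step: step 6

Remark on the chemistry (assumption): in step 5 the (S,S) catalyst is taken to direct the enol ether to the Si face of aldehyde 7, which gives the (S) carbinol. The configuration of 18 is to be confirmed on its MTPA esters, and the mirror-image catalyst serves if the sense proves to be the reverse.

Step 1
Reactants: 1 3,4-dimethoxybenzaldehyde; 2 geranyl bromide [(2E)-1-bromo-3,7-dimethylocta-2,6-diene]
Product: 7 2-[(2E)-3,7-dimethylocta-2,6-dien-1-yl]-3,4-dimethoxybenzaldehyde, via lithium α-amino alkoxide 3 (not isolated), via C2-lithiated amino alkoxide 4 (not isolated), via arylcopper species 5 (not isolated), via geranylated amino alkoxide 6 (not isolated)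
Conditions: LiN(Me)CH2CH2NMe2 (from MeNHCH2CH2NMe2 + n-BuLi), THF, −20 °C; n-BuLi, −20 °C; CuBr·SMe2, −78 °C; 2, −78 °C → rt; H2O
Reagents that add atoms: none
Why: The lithium amide adds to the aldehyde to give 3, whose chelating amino alkoxide together with the 3-OMe group directs lithiation to C2 (α-amino alkoxide directed ortho-lithiation), and the derived arylcopper should couple with the allylic bromide at its primary carbon (SN2) with the E alkene untouched before water releases the aldehyde.

Step 2
Reactants: 8 3,5-difluoroanisole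
Product: 11 1-(2,6-difluoro-4-methoxyphenyl)ethanone, via 2,6-difluoro-4-methoxyphenyllithium 9 (not isolated), via lithium hemiaminal adduct 10 (not isolated)
Conditions: n-BuLi, THF, −78 °C; MeC(O)N(OMe)Me, −78 → 0 °C; H2O
Reagents that add atoms: N-methoxy-N-methylacetamide, CC(=O)N(C)OC
Why: The C–H between the two fluorines is by far the most acidic ring position, so the directed ortho-lithiation is regiospecific, −78 °C prevents aryne formation, and the chelated tetrahedral adduct of the N-methoxy-N-methylamide releases the ketone only on work-up.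

Step 3
Reactants: 11 1-(2,6-difluoro-4-methoxyphenyl)ethanone; 12 2-methylbut-3-en-2-ol
Product: 14 1-{2-fluoro-4-methoxy-6-[(2-methylbut-3-en-2-yl)oxy]phenyl}ethanone, via sodium 2-methylbut-3-en-2-olate 13 (not isolated)
Conditions: 12 (1.5 equiv), NaH (1.2 equiv), THF, 0 °C; then 11, 0 °C → rt
Reagents that add atoms: none
Why: SNAr at a C–F bond ortho to the acetyl group; the two fluorines are equivalent so no regiochemistry arises, the first alkoxy group deactivates the ring against a second substitution, and the ether formed is both the mask of O5 (no phenoxide to shut down step 6) and the carrier of the future 6-prenyl group.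

Step 4
Reactants: 14 1-{2-fluoro-4-methoxy-6-[(2-methylbut-3-en-2-yl)oxy]phenyl}ethanone
Product: 16 (1-{2-fluoro-4-methoxy-6-[(2-methylbut-3-en-2-yl)oxy]phenyl}ethenyl)oxy(trimethyl)silane, via lithium enolate 15 (not isolated)
Conditions: LiN(SiMe3)2, THF, −78 °C; Me3SiCl, −78 → 0 °C; used crude after non-aqueous work-up
Reagents that add atoms: chlorotrimethylsilane, C[Si](C)(C)Cl
Why: The methyl group is the only enolisable position, so kinetic deprotonation and O-silylation should give the single enol silane needed for the Mukaiyama aldol without acid that would endanger the tertiary allyl ether.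

Step 5
Reactants: 16 the trimethylsilyl enol ether; 7 2-[(2E)-3,7-dimethylocta-2,6-dien-1-yl]-3,4-dimethoxybenzaldehyde
Product: 18 (3S)-3-{2-[(2E)-3,7-dimethylocta-2,6-dien-1-yl]-3,4-dimethoxyphenyl}-1-{2-fluoro-4-methoxy-6-[(2-methylbut-3-en-2-yl)oxy]phenyl}-3-hydroxypropan-1-one, via trichlorosilyl aldolate 17 (not isolated)
Conditions: SiCl4, (S,S)-bisphosphoramide catalyst (two N,N'-dimethyl-1,1'-binaphthyl-2,2'-diamine-derived cyclic phosphoramides joined by an N,N'-dimethylpentane-1,5-diamine tether, 5 mol%), iPr2NEt (10 mol%), CH2Cl2, −78 °C; aq. NaHCO3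
Reagents that add atoms: none
Why: Mukaiyama aldol under Lewis-base activation of SiCl4, in which the catalyst-bound trichlorosilyl cation binds aldehyde 7 and shields one face so that the enol ether adds to the Si face and sets C2 as (S) (catalyst control), while the catalytic amine scavenges HCl that would threaten the tertiary allyl ether and the geranyl chain.

Step 6
Reactants: 18 the (3S)-β-hydroxy ketone
Product: 21 (2S)-2-{2-[(2E)-3,7-dimethylocta-2,6-dien-1-yl]-3,4-dimethoxyphenyl}-7-methoxy-5-[(2-methylbut-3-en-2-yl)oxy]-2,3-dihydro-4H-chromen-4-one, via potassium alkoxide 19 (not isolated), via anionic σ-adduct 20 (not isolated)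
Conditions: KN(SiMe3)2 (1.0 equiv), THF, −78 → 0 °C; pH 7 phosphate buffer
Reagents that add atoms: none
Why: Deprotonation gives potassium alkoxide 19, which adds to C8a of ring A to give σ-adduct 20, the charge being relayed through C4a into the C4 carbonyl, and loss of fluoride restores the arene (SNAr, addition–elimination). The closest known reaction type is the intramolecular O-arylation of alcohols by ortho-fluoroaryl ketones that gives chroman-4-ones. Ring C closes in a formal 6-endo-trig conjugate addition to the C8a=C4a–C4=O unit followed by β-elimination of fluoride. No stereocenter is formed: C2 keeps the (S) configuration from step 5 because the C2–O1 bond is never broken, and C8a of 20 is only transiently tetrahedral. The step needs ring closure to outrun retro-aldol cleavage and E1cB dehydration of 19 and to spare the product from base; fluoride as leaving group, O5 and O7 meta to C8a, O5 kept as an ether (no phenoxide), low temperature and a single equivalent of base that ends as KF should secure this.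

Step 7
Reactants: 21 the (2S)-5-O-(2-methylbut-3-en-2-yl) flavanone
Product: 23 (2S)-2-{2-[(2E)-3,7-dimethylocta-2,6-dien-1-yl]-3,4-dimethoxyphenyl}-5-hydroxy-7-methoxy-6-(3-methylbut-2-en-1-yl)-2,3-dihydro-4H-chromen-4-one, via ortho-dienone 22 (not isolated)
Conditions: PhMe, 110 °C, sealed tube, N2
Reagents that add atoms: none
Why: Aromatic Claisen rearrangement, in which the [3,3] shift of the 1,1-dimethylallyl aryl ether can only reach C6, the one free position ortho to O5 (C4a is substituted), giving dienone 22 that tautomerises to the hydrogen-bonded 5-hydroxy-6-prenyl ring A under neutral conditions that should leave C2 and the side-chain alkenes untouched.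

**Compound list**

1 | 3,4-dimethoxybenzaldehyde | COc1ccc(C=O)cc1OC | starting material
2 | geranyl bromide, (2E)-1-bromo-3,7-dimethylocta-2,6-diene | BrC/C=C(\C)CCC=C(C)C | starting material
3 | lithium α-amino alkoxide, lithium (3,4-dimethoxyphenyl){[2-(dimethylamino)ethyl](methyl)amino}methanolate, racemic at the carbinol carbon | COc1ccc(C(O[Li])N(C)CCN(C)C)cc1OC | intermediate
4 | C2-lithiated amino alkoxide (lithium at the ring carbon between the side chain and the 3-OMe group) | COc1ccc(C(O[Li])N(C)CCN(C)C)c([Li])c1OC | intermediate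
5 | arylcopper species derived from 4 | COc1ccc(C(O[Li])N(C)CCN(C)C)c([Cu])c1OC | intermediate
6 | geranylated amino alkoxide (E alkene) | COc1ccc(C(O[Li])N(C)CCN(C)C)c(C/C=C(\C)CCC=C(C)C)c1OC | intermediate
7 | 2-[(2E)-3,7-dimethylocta-2,6-dien-1-yl]-3,4-dimethoxybenzaldehyde | COc1ccc(C=O)c(C/C=C(\C)CCC=C(C)C)c1OC | intermediate
8 | 3,5-difluoroanisole | COc1cc(F)cc(F)c1 | starting material
9 | 2,6-difluoro-4-methoxyphenyllithium | COc1cc(F)c([Li])c(F)c1 | intermediate
10 | lithium hemiaminal adduct of 9 with N-methoxy-N-methylacetamide | COc1cc(F)c(C(C)(O[Li])N(C)OC)c(F)c1 | intermediate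
11 | 1-(2,6-difluoro-4-methoxyphenyl)ethanone | CC(=O)c1c(F)cc(OC)cc1F | intermediate
12 | 2-methylbut-3-en-2-ol | C=CC(C)(C)O | starting material
13 | sodium 2-methylbut-3-en-2-olate | C=CC(C)(C)[O-].[Na+] | intermediate
14 | 1-{2-fluoro-4-methoxy-6-[(2-methylbut-3-en-2-yl)oxy]phenyl}ethanone | CC(=O)c1c(F)cc(OC)cc1OC(C)(C)C=C | intermediate
15 | lithium enolate of 14 | C=C(O[Li])c1c(F)cc(OC)cc1OC(C)(C)C=C | intermediate
16 | (1-{2-fluoro-4-methoxy-6-[(2-methylbut-3-en-2-yl)oxy]phenyl}ethenyl)oxy(trimethyl)silane | C=C(O[Si](C)(C)C)c1c(F)cc(OC)cc1OC(C)(C)C=C | intermediate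
17 | trichlorosilyl ether of the (3S)-aldol | COc1cc(F)c(C(=O)C[C@H](O[Si](Cl)(Cl)Cl)c2ccc(OC)c(OC)c2C/C=C(\C)CCC=C(C)C)c(OC(C)(C)C=C)c1 | intermediate
18 | (3S)-3-{2-[(2E)-3,7-dimethylocta-2,6-dien-1-yl]-3,4-dimethoxyphenyl}-1-{2-fluoro-4-methoxy-6-[(2-methylbut-3-en-2-yl)oxy]phenyl}-3-hydroxypropan-1-one | COc1cc(F)c(C(=O)C[C@H](O)c2ccc(OC)c(OC)c2C/C=C(\C)CCC=C(C)C)c(OC(C)(C)C=C)c1 | intermediate
19 | potassium alkoxide of 18, (3S) | COc1cc(F)c(C(=O)C[C@H]([O-])c2ccc(OC)c(OC)c2C/C=C(\C)CCC=C(C)C)c(OC(C)(C)C=C)c1.[K+] | intermediate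
20 | anionic σ-adduct at C8a (potassium dienolate, 2S, C8a transiently tetrahedral, either configuration) | COC1=CC2(F)O[C@H](c3ccc(OC)c(OC)c3C/C=C(\C)CCC=C(C)C)CC([O-])=C2C(OC(C)(C)C=C)=C1.[K+] | intermediate
21 | (2S)-2-{2-[(2E)-3,7-dimethylocta-2,6-dien-1-yl]-3,4-dimethoxyphenyl}-7-methoxy-5-[(2-methylbut-3-en-2-yl)oxy]-2,3-dihydro-4H-chromen-4-one | COc1cc2c(c(OC(C)(C)C=C)c1)C(=O)C[C@@H](c1ccc(OC)c(OC)c1C/C=C(\C)CCC=C(C)C)O2 | intermediate
22 | ortho-dienone of the Claisen rearrangement (2S, C6 tetrahedral, either configuration) | COC1=CC2=C(C(=O)C1CC=C(C)C)C(=O)C[C@@H](c1ccc(OC)c(OC)c1C/C=C(\C)CCC=C(C)C)O2 | intermediate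
23 | (2S)-2-{2-[(2E)-3,7-dimethylocta-2,6-dien-1-yl]-3,4-dimethoxyphenyl}-5-hydroxy-7-methoxy-6-(3-methylbut-2-en-1-yl)-2,3-dihydro-4H-chromen-4-one | COc1cc2c(c(O)c1CC=C(C)C)C(=O)C[C@@H](c1ccc(OC)c(OC)c1C/C=C(\C)CCC=C(C)C)O2 | target

**Total step count:** 7.
**Longest linear sequence:** 6 steps (steps 2 to 7, from 8 to 23). Step 1 supplies aldehyde 7 for step 5.

**Steps most likely to fail**

Step 6. Alkoxide 19 may fragment by retro-aldol and recombine before it cyclises, which would erode the enantiomeric purity, or it may dehydrate by E1cB to the chalcone; displacement may also be slow on the electron-rich ring A. The fallback sets out from 18 and closes the same O1–C8a bond at a stage that has no aldol stereocenter to lose. Oxidation of 18 with DMP (the triacetoxy periodinane, CH2Cl2, NaHCO3) should give 1-{2-fluoro-4-methoxy-6-[(2-methylbut-3-en-2-yl)oxy]phenyl}-3-{2-[(2E)-3,7-dimethylocta-2,6-dien-1-yl]-3,4-dimethoxyphenyl}propane-1,3-dione F1. Its enol oxygen should displace the fluoride with K2CO3 in DMF at 50 °C, the standard flavone closure of 2-fluoroaryl 1,3-diketones, to give 2-{2-[(2E)-3,7-dimethylocta-2,6-dien-1-yl]-3,4-dimethoxyphenyl}-7-methoxy-5-[(2-methylbut-3-en-2-yl)oxy]-4H-chromen-4-one F2. A copper hydride conjugate reduction, a reaction type known for 2-substituted chromones, would then set C2: Cu(OAc)2, DTBM-SEGPHOS (the enantiomer that gives 2S), (EtO)2MeSiH, tBuOH, PhMe. It leaves the isolated alkenes alone and comes back to the route at 21.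

Step 5. Facial selectivity may be poor with the ortho-substituted, electron-rich aldehyde, and the Lewis acid may ionise or prematurely rearrange the tertiary allyl ether. The fallback sets out from 14 and 7 and avoids Lewis acids. A Claisen–Schmidt condensation (Ba(OH)2·8H2O, MeOH, rt) should give (2E)-1-{2-fluoro-4-methoxy-6-[(2-methylbut-3-en-2-yl)oxy]phenyl}-3-{2-[(2E)-3,7-dimethylocta-2,6-dien-1-yl]-3,4-dimethoxyphenyl}prop-2-en-1-one F3. Enantioselective conjugate borylation (CuCl, NaOtBu, a Josiphos-type ferrocenyl bisphosphine of the enantiomer that gives 3S, B2pin2, MeOH, THF) should give the (3S)-3-(4,4,5,5-tetramethyl-1,3,2-dioxaborolan-2-yl) ketone F4. Oxidation with NaBO3·4H2O in THF/H2O replaces boron by hydroxyl with retention and comes back to the route at 18.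

Step 3. The tertiary alkoxide may deprotonate the methyl ketone instead of attacking the ring; the enolate is inert to SNAr and can self-condense, and the hindered alkoxide is slow. The fallback sets out from 8 and does the substitution on a non-enolisable aldehyde. Lithiation as in step 2 (aryllithium 9) and a DMF quench should give 2,6-difluoro-4-methoxybenzaldehyde F5. SNAr with alkoxide 13 (THF, 0 °C) should give 2-fluoro-4-methoxy-6-[(2-methylbut-3-en-2-yl)oxy]benzaldehyde F6. Addition of MeMgBr (THF, −78 °C) gives racemic 1-{2-fluoro-4-methoxy-6-[(2-methylbut-3-en-2-yl)oxy]phenyl}ethanol F7, and oxidation with DMP comes back to the route at 14.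

**Further compounds**

F1 | step 6 | 1-{2-fluoro-4-methoxy-6-[(2-methylbut-3-en-2-yl)oxy]phenyl}-3-{2-[(2E)-3,7-dimethylocta-2,6-dien-1-yl]-3,4-dimethoxyphenyl}propane-1,3-dione | COc1cc(F)c(C(=O)CC(=O)c2ccc(OC)c(OC)c2C/C=C(\C)CCC=C(C)C)c(OC(C)(C)C=C)c1
F2 | step 6 | 2-{2-[(2E)-3,7-dimethylocta-2,6-dien-1-yl]-3,4-dimethoxyphenyl}-7-methoxy-5-[(2-methylbut-3-en-2-yl)oxy]-4H-chromen-4-one | COc1cc2c(c(OC(C)(C)C=C)c1)C(=O)C=C(c1ccc(OC)c(OC)c1C/C=C(\C)CCC=C(C)C)O2
F3 | step 5 | (2E)-1-{2-fluoro-4-methoxy-6-[(2-methylbut-3-en-2-yl)oxy]phenyl}-3-{2-[(2E)-3,7-dimethylocta-2,6-dien-1-yl]-3,4-dimethoxyphenyl}prop-2-en-1-one | COc1cc(F)c(C(=O)/C=C/c2ccc(OC)c(OC)c2C/C=C(\C)CCC=C(C)C)c(OC(C)(C)C=C)c1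
F4 | step 5 | (3S)-3-{2-[(2E)-3,7-dimethylocta-2,6-dien-1-yl]-3,4-dimethoxyphenyl}-1-{2-fluoro-4-methoxy-6-[(2-methylbut-3-en-2-yl)oxy]phenyl}-3-(4,4,5,5-tetramethyl-1,3,2-dioxaborolan-2-yl)propan-1-one | COc1cc(F)c(C(=O)C[C@H](B3OC(C)(C)C(C)(C)O3)c2ccc(OC)c(OC)c2C/C=C(\C)CCC=C(C)C)c(OC(C)(C)C=C)c1
F5 | step 3 | 2,6-difluoro-4-methoxybenzaldehyde | COc1cc(F)c(C=O)c(F)c1
F6 | step 3 | 2-fluoro-4-methoxy-6-[(2-methylbut-3-en-2-yl)oxy]benzaldehyde | COc1cc(F)c(C=O)c(OC(C)(C)C=C)c1
F7 | step 3 | 1-{2-fluoro-4-methoxy-6-[(2-methylbut-3-en-2-yl)oxy]phenyl}ethanol, racemic | COc1cc(F)c(C(C)O)c(OC(C)(C)C=C)c1
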